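**Plan**

- Retrosynthesis: the coumarate C–O bond is cut first (Mitsunobu), then C4–C15 (Stille on a C3=C4 enol triflate); the triflate is the reduced form of a ring A enone C2=C3–C4=O.
- The enone is cut at C2–C3 and C5–C10 together. In ring A the unit C3–C4–C5 can be a methyl ketone (C4=O, donor at C5 and C3) and the unit C10–C1–C2 a β-methyl enal (acceptor at C10 and C2). C5–C10 is also the fusion bond of ring B, so a Michael addition (C5 to C10) followed by aldol condensation (C3 to C2) closes both rings from an open chain, and the C2 oxygen leaves as water.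
- The chain is (R)-limonene cut at its ring double bond: the six ring carbons become C10, C5, C6, C7, C8, C9 of ring B, the ring methyl becomes C14 and the isopropenyl group C11–C13. The cut ends are lengthened by C4/C3 (Wittig) and C1/C2 (Horner–Wadsworth–Emmons), and the bond that was cut is re-made as C5–C10.
- Forward order: chain; rings B and A in step 5; enol triflate; isopropenyl to methyl acrylate; C15; coumarate.
- Stereochemistry: C7 from the chiral pool; C10 by 1,4-induction in the chair Michael transition state (methyl axial); C5 by equilibration next to the C4 ketone (trans fusion); C3=C4 by regiospecific enolate formation; the E-cinnamate from p-coumaric acid.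

Key step: step 5

Remark: salt 3 is taken as a stock Wittig salt (the known adduct of PPh3 and 1-chloroethyl methyl ether), and 1 is used as the commercial cis/trans mixture of the (4R) series, since both epoxide isomers give the same keto-aldehyde.

**Step 1**
Reactants: 1 (4R)-limonene 1,2-oxide
Product: 2 (3R)-6-oxo-3-(prop-1-en-2-yl)heptanal
Conditions: H5IO6 (1.1 equiv), THF/H2O, 0 °C to rt
Reagents that add atoms: water, O
Why: Periodic acid hydrolyses the trisubstituted epoxide and cleaves the resulting 1,2-diol in the same flask (Malaprade glycol cleavage), which opens the limonene ring between the future C10 and C5 and leaves the isopropenyl-bearing stereocenter (future C7) untouched.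

**Step 2**
Reactants: 2 (3R)-6-oxo-3-(prop-1-en-2-yl)heptanal; 3 (1-methoxyethyl)triphenylphosphonium chloride
Product: 5 (5R)-8-methoxy-5-(prop-1-en-2-yl)non-7-en-2-one as an E/Z mixture, via ylide (1-methoxyethylidene)triphenylphosphorane 4 (not isolated)
Conditions: 3, KN(SiMe3)2, THF, −78 °C; then 2, −78 to 0 °C
Reagents that add atoms: (1-methoxyethyl)triphenylphosphonium chloride 3, COC(C)[P+](c1ccccc1)(c1ccccc1)c1ccccc1.[Cl-]
Why: Wittig olefination in which the non-stabilised alkoxy ylide should take the aldehyde much faster than the methyl ketone at low temperature; the methyl enol ether is the masked C4 ketone carrying C3, and its alkene geometry is lost on later hydrolysis.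

**Step 3**
Reactants: 5 (5R)-8-methoxy-5-(prop-1-en-2-yl)non-7-en-2-one; 6 diethyl (cyanomethyl)phosphonate
Product: 8 (6R)-9-methoxy-3-methyl-6-(prop-1-en-2-yl)deca-2,8-dienenitrile as alkene isomer mixtures, via sodium phosphonate carbanion 7 (not isolated)
Conditions: 6, NaH, THF, 0 °C; then 5, 0 °C to rt
Reagents that add atoms: diethyl (cyanomethyl)phosphonate 6, CCOP(=O)(CC#N)OCC
Why: Horner–Wadsworth–Emmons olefination of the remaining methyl ketone adds C1 and C2 and makes the trisubstituted C10=C1 alkene; both alkene isomers are carried on because they should converge in step 5.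

**Step 4**
Reactants: 8 (6R)-9-methoxy-3-methyl-6-(prop-1-en-2-yl)deca-2,8-dienenitrile
Product: 10 (6R)-3-methyl-9-oxo-6-(prop-1-en-2-yl)dec-2-enal as a 2E/2Z mixture, via N-diisobutylaluminio aldimine 9 (not isolated)
Conditions: i-Bu2AlH (1.2 equiv), toluene, −78 °C; then 1 M aq. HCl, THF, 0 °C to rt
Reagents that add atoms: water, O
Why: Partial hydride reduction of the conjugated nitrile stops at the N-aluminio imine, and the acidic work-up hydrolyses this imine to the enal and the methyl enol ether to the methyl ketone, so one operation unveils the acceptor (C10=C1–C2HO) and the donor (C3–C4(=O)–C5).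

**Step 5**
Reactants: 10 (6R)-3-methyl-9-oxo-6-(prop-1-en-2-yl)dec-2-enal
Product: 12 (4aS,7R,8aR)-4a-methyl-7-(prop-1-en-2-yl)-4a,5,6,7,8,8a-hexahydronaphthalen-1(4H)-one, via Michael adduct keto-aldehyde 11 (not isolated)
Conditions: pyrrolidine (0.5 equiv), AcOH (0.5 equiv), toluene, rt then 60 °C
Reagents that add atoms: none
Why: Pyrrolidinium acetate converts the enal into its iminium ion and the methyl ketone into its enamines; the internal enamine carbon C5 adds to the fully substituted iminium carbon C10 (Michael addition, 6-(enolexo)-exo-trig closure of ring B) to give, after turnover, keto-aldehyde 11, whose C2 iminium is then attacked by the methyl-side enamine carbon C3 (Mannich-type aldol, 6-(enolendo)-exo-trig closure of ring A), and loss of the amine, i.e. of water overall, gives the conjugated enone. The closest known reaction type is the amine-mediated Robinson-type Michael/aldol condensation in which a ketone (through both alpha carbons) and an enal (through C-beta and C=O) give a cyclohex-2-enone, here run within one chain so that the first bond also closes ring B. C10 is set in the chair transition state of the Michael closure, in which the C7 isopropenyl group inherited from limonene and the long iminium-bearing C1–C2 arm should lie equatorial and the C14 methyl axial, cis to the C7 side chain; both enal isomers should converge because their iminium ions interconvert through the dienamine. C5 is set by equilibration, since it stays enolisable next to the C4 carbonyl and the trans-fused ring system with the C7 group equatorial should be the more stable epimer. The step needs C5 rather than C3 to be the Michael donor and C3 rather than C1 or C5 to be the aldol donor: ring size secures both (six against eight atoms for the first closure, six against four for the second), and the isopropenyl alkene is inert to the weakly acidic amine medium.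

**Step 6**
Reactants: 12 (4aS,7R,8aR)-4a-methyl-7-(prop-1-en-2-yl)-4a,5,6,7,8,8a-hexahydronaphthalen-1(4H)-one
Product: 14 (4aS,7R,8aR)-4a-methyl-7-(prop-1-en-2-yl)-3,4,4a,5,6,7,8,8a-octahydronaphthalen-1-yl trifluoromethanesulfonate, via lithium enolate 13 (not isolated)
Conditions: LiBH(s-Bu)3 (1.1 equiv), THF, −78 °C; then PhNTf2, −78 °C to rt
Reagents that add atoms: N-phenylbis(trifluoromethanesulfonimide), O=S(=O)(N(c1ccccc1)S(=O)(=O)C(F)(F)F)C(F)(F)F
Why: Conjugate (1,4) hydride addition to the cyclohexenone, which has no exocyclic beta substituent, gives the C3=C4 enolate regiospecifically, and O-triflation fixes the target's C3=C4 alkene without touching the C5 stereocenter.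

**Step 7**
Reactants: 14 (4aS,7R,8aR)-4a-methyl-7-(prop-1-en-2-yl)-3,4,4a,5,6,7,8,8a-octahydronaphthalen-1-yl trifluoromethanesulfonate
Product: 15 (4aS,7R,8aR)-7-(3-hydroxyprop-1-en-2-yl)-4a-methyl-3,4,4a,5,6,7,8,8a-octahydronaphthalen-1-yl trifluoromethanesulfonate
Conditions: SeO2 (0.5 equiv), t-BuOOH (3 equiv), CH2Cl2, rt
Reagents that add atoms: tert-butyl hydroperoxide, CC(C)(C)OO (terminal oxidant; the oxygen is relayed through SeO2, O=[Se]=O)
Why: Riley-type allylic oxidation (ene reaction, then [2,3]-shift) should take the methyl group of the isopropenyl unit, the only electron-rich alkene, because the enol triflate is deactivated; any over-oxidised aldehyde is the intermediate of step 8 and converges there.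

**Step 8**
Reactants: 15 (4aS,7R,8aR)-7-(3-hydroxyprop-1-en-2-yl)-4a-methyl-3,4,4a,5,6,7,8,8a-octahydronaphthalen-1-yl trifluoromethanesulfonate
Product: 17 2-[(2R,4aS,8aR)-4a-methyl-8-(trifluoromethanesulfonyloxy)-1,2,3,4,4a,5,6,8a-octahydronaphthalen-2-yl]prop-2-enoic acid, via acrolein 16 (not isolated)
Conditions: TEMPO (0.1 equiv), NaOCl (0.05 equiv), NaClO2 (2 equiv), MeCN/phosphate buffer (pH 6.7), 35 °C
Reagents that add atoms: NaClO2, [Na+].[O-]Cl=O
Why: The TEMPO-derived oxoammonium ion oxidises the primary allylic alcohol to the 2-substituted acrolein 16, and chlorite takes it on to the acid in the same flask (Pinnick oxidation), conditions the enol triflate should tolerate.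

**Step 9**
Reactants: 17 2-[(2R,4aS,8aR)-4a-methyl-8-(trifluoromethanesulfonyloxy)-1,2,3,4,4a,5,6,8a-octahydronaphthalen-2-yl]prop-2-enoic acid
Product: 18 methyl 2-[(2R,4aS,8aR)-4a-methyl-8-(trifluoromethanesulfonyloxy)-1,2,3,4,4a,5,6,8a-octahydronaphthalen-2-yl]prop-2-enoate
Conditions: MeI, K2CO3, DMF, rt
Reagents that add atoms: iodomethane, CI
Why: SN2 O-methylation of the carboxylate installs the methyl acrylate under conditions too mild to deconjugate it or to epimerise C7.

**Step 10**
Reactants: 18 methyl 2-[(2R,4aS,8aR)-4a-methyl-8-(trifluoromethanesulfonyloxy)-1,2,3,4,4a,5,6,8a-octahydronaphthalen-2-yl]prop-2-enoate; 19 (tributylstannyl)methanol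
Product: 20 methyl 2-[(2R,4aR,8aR)-8-(hydroxymethyl)-4a-methyl-1,2,3,4,4a,5,6,8a-octahydronaphthalen-2-yl]prop-2-enoate
Conditions: 19 (1.5 equiv), Pd(PPh3)4 (10 mol %), LiCl (3 equiv), 1,4-dioxane, 95 °C
Reagents that add atoms: (tributylstannyl)methanol 19, CCCC[Sn](CCCC)(CCCC)CO
Why: Stille cross-coupling: oxidative addition of the enol triflate to zerovalent palladium, selective transfer of the oxygen-activated hydroxymethyl group from tin and reductive elimination put C15 on C4 at the alcohol oxidation level with the alkene held at C3=C4.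

**Step 11**
Reactants: 20 methyl 2-[(2R,4aR,8aR)-8-(hydroxymethyl)-4a-methyl-1,2,3,4,4a,5,6,8a-octahydronaphthalen-2-yl]prop-2-enoate; 21 (E)-4-hydroxycinnamic acid (p-coumaric acid)
Product: 22 methyl 2-[(2R,4aR,8aR)-8-({[(2E)-3-(4-hydroxyphenyl)prop-2-enoyl]oxy}methyl)-4a-methyl-1,2,3,4,4a,5,6,8a-octahydronaphthalen-2-yl]prop-2-enoate (CNP0161949.1)
Conditions: 21 (1.2 equiv), PPh3, DIAD, THF, 0 °C to rt
Reagents that add atoms: (E)-4-hydroxycinnamic acid 21, OC(=O)/C=C/c1ccc(O)cc1
Why: Mitsunobu esterification in which the carboxylic acid, far more acidic than the phenol, is the pronucleophile that displaces the primary allylic oxyphosphonium group at C15, so no phenol protection is needed and the E-alkene of the acid is carried over unchanged.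

**Compound list**

1 | (4R)-limonene 1,2-oxide, i.e. (4R)-1-methyl-4-(prop-1-en-2-yl)-7-oxabicyclo[4.1.0]heptane, cis/trans mixture | CC(=C)[C@@H]1CCC2(C)OC2C1 | starting material
2 | (3R)-6-oxo-3-(prop-1-en-2-yl)heptanal | CC(=C)[C@@H](CC=O)CCC(C)=O | intermediate
3 | (1-methoxyethyl)triphenylphosphonium chloride | COC(C)[P+](c1ccccc1)(c1ccccc1)c1ccccc1.[Cl-] | starting material
4 | (1-methoxyethylidene)triphenylphosphorane (ylide, formed in the flask) | COC(C)=P(c1ccccc1)(c1ccccc1)c1ccccc1 | intermediate
5 | (5R)-8-methoxy-5-(prop-1-en-2-yl)non-7-en-2-one (E/Z mixture) | CC(=C)[C@@H](CC=C(C)OC)CCC(C)=O | intermediate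
6 | diethyl (cyanomethyl)phosphonate | CCOP(=O)(CC#N)OCC | starting material
7 | sodium salt of the carbanion of 6 (formed in the flask) | [Na+].CCOP(=O)([CH-]C#N)OCC | intermediate
8 | (6R)-9-methoxy-3-methyl-6-(prop-1-en-2-yl)deca-2,8-dienenitrile (alkene isomer mixtures) | CC(=C)[C@@H](CC=C(C)OC)CCC(C)=CC#N | intermediate
9 | N-diisobutylaluminio aldimine of (6R)-9-methoxy-3-methyl-6-(prop-1-en-2-yl)deca-2,8-dienal (formed in the flask) | CC(=C)[C@@H](CC=C(C)OC)CCC(C)=CC=N[Al](CC(C)C)CC(C)C | intermediate
10 | (6R)-3-methyl-9-oxo-6-(prop-1-en-2-yl)dec-2-enal (2E/2Z mixture) | CC(=C)[C@@H](CCC(C)=O)CCC(C)=CC=O | intermediate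
11 | 2-[(1S,2R,4R)-2-acetyl-1-methyl-4-(prop-1-en-2-yl)cyclohexyl]acetaldehyde (formed in the flask) | C=C(C)[C@@H]1CC[C@@](C)(CC=O)[C@H](C(C)=O)C1 | intermediate
12 | (4aS,7R,8aR)-4a-methyl-7-(prop-1-en-2-yl)-4a,5,6,7,8,8a-hexahydronaphthalen-1(4H)-one | C=C(C)[C@@H]1CC[C@@]2(C)CC=CC(=O)[C@@H]2C1 | intermediate
13 | lithium (4aS,7R,8aR)-4a-methyl-7-(prop-1-en-2-yl)-3,4,4a,5,6,7,8,8a-octahydronaphthalen-1-olate (formed in the flask) | C=C(C)[C@@H]1CC[C@@]2(C)CCC=C([O-])[C@@H]2C1.[Li+] | intermediate
14 | (4aS,7R,8aR)-4a-methyl-7-(prop-1-en-2-yl)-3,4,4a,5,6,7,8,8a-octahydronaphthalen-1-yl trifluoromethanesulfonate | C=C(C)[C@@H]1CC[C@@]2(C)CCC=C(OS(=O)(=O)C(F)(F)F)[C@@H]2C1 | intermediate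
15 | (4aS,7R,8aR)-7-(3-hydroxyprop-1-en-2-yl)-4a-methyl-3,4,4a,5,6,7,8,8a-octahydronaphthalen-1-yl trifluoromethanesulfonate | C=C(CO)[C@@H]1CC[C@@]2(C)CCC=C(OS(=O)(=O)C(F)(F)F)[C@@H]2C1 | intermediate
16 | (4aS,7R,8aR)-4a-methyl-7-(3-oxoprop-1-en-2-yl)-3,4,4a,5,6,7,8,8a-octahydronaphthalen-1-yl trifluoromethanesulfonate (formed in the flask) | C=C(C=O)[C@@H]1CC[C@@]2(C)CCC=C(OS(=O)(=O)C(F)(F)F)[C@@H]2C1 | intermediate
17 | 2-[(2R,4aS,8aR)-4a-methyl-8-(trifluoromethanesulfonyloxy)-1,2,3,4,4a,5,6,8a-octahydronaphthalen-2-yl]prop-2-enoic acid | C=C(C(=O)O)[C@@H]1CC[C@@]2(C)CCC=C(OS(=O)(=O)C(F)(F)F)[C@@H]2C1 | intermediate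
18 | methyl 2-[(2R,4aS,8aR)-4a-methyl-8-(trifluoromethanesulfonyloxy)-1,2,3,4,4a,5,6,8a-octahydronaphthalen-2-yl]prop-2-enoate | C=C(C(=O)OC)[C@@H]1CC[C@@]2(C)CCC=C(OS(=O)(=O)C(F)(F)F)[C@@H]2C1 | intermediate
19 | (tributylstannyl)methanol | CCCC[Sn](CCCC)(CCCC)CO | starting material
20 | methyl 2-[(2R,4aR,8aR)-8-(hydroxymethyl)-4a-methyl-1,2,3,4,4a,5,6,8a-octahydronaphthalen-2-yl]prop-2-enoate | C=C(C(=O)OC)[C@@H]1CC[C@@]2(C)CCC=C(CO)[C@@H]2C1 | intermediate
21 | (E)-4-hydroxycinnamic acid (p-coumaric acid) | OC(=O)/C=C/c1ccc(O)cc1 | starting material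
22 | methyl 2-[(2R,4aR,8aR)-8-({[(2E)-3-(4-hydroxyphenyl)prop-2-enoyl]oxy}methyl)-4a-methyl-1,2,3,4,4a,5,6,8a-octahydronaphthalen-2-yl]prop-2-enoate | C=C(C(=O)OC)[C@@H]1CC[C@@]2(C)CCC=C(COC(=O)/C=C/c3ccc(O)cc3)[C@@H]2C1 | target

Total step count: 11. Longest linear sequence: 11 steps (from 1; compounds 3, 6, 19 and 21 are purchased).

**Steps most likely to fail**

Step 5. The risk is weak facial discrimination at the trigonal C10 during the Michael closure (methyl against the C1–C2 arm for the axial site), or stalling after the first ring because an unactivated ketone must attack a fully substituted enal carbon. The fallback sets out from nitrile 8. Reduction with i-Bu2AlH and a buffered work-up (aqueous potassium sodium tartrate, pH 7) keeps the enol ether and should give the enol ether enal (6R)-9-methoxy-3-methyl-6-(prop-1-en-2-yl)deca-2,8-dienal F1. TiCl4 (CH2Cl2, −78 °C) then triggers a Mukaiyama–Michael closure of the enol ether carbon C5 onto the Lewis-acid-bound enal, and aqueous work-up gives keto-aldehyde 11, now isolated so that C10 epimers can be separated. KOH in MeOH effects the aldol condensation and the equilibration at C5, and the route is rejoined at enone 12.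

Step 7. The risk is sluggish or unselective allylic oxidation (attack at the C7 hydrogen or at ring positions, or selenium-bound by-products). The fallback sets out from triflate 14. Ene-type allylic chlorination of the isopropenyl group (NaOCl, CeCl3·7H2O, CH2Cl2/H2O, 0 °C) should give the allylic chloride (4aS,7R,8aR)-7-(3-chloroprop-1-en-2-yl)-4a-methyl-3,4,4a,5,6,7,8,8a-octahydronaphthalen-1-yl trifluoromethanesulfonate F2. Displacement with KOAc (DMF, 60 °C) gives the acetate 2-[(2R,4aS,8aR)-4a-methyl-8-(trifluoromethanesulfonyloxy)-1,2,3,4,4a,5,6,8a-octahydronaphthalen-2-yl]prop-2-en-1-yl acetate F3, and brief methanolysis (K2CO3, MeOH, 0 °C) returns to alcohol 15.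

Step 10. The risk is slow transfer of the hydroxymethyl group from tin to the hindered alkenylpalladium species, so that loss of the triflate by reduction, butyl transfer or Heck-type reaction with the acrylate competes. The fallback sets out from triflate 18. Palladium-catalysed formylation (CO 1 atm, Et3SiH, Pd(OAc)2, dppp, Et3N, DMF, 70 °C) should give the enal methyl 2-[(2R,4aR,8aR)-8-formyl-4a-methyl-1,2,3,4,4a,5,6,8a-octahydronaphthalen-2-yl]prop-2-enoate F4. Luche reduction (NaBH4, CeCl3·7H2O, MeOH, −40 °C) reduces the aldehyde 1,2 in the presence of the acrylate and returns to alcohol 20.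

**Further compounds**

F1 | step 5 | (6R)-9-methoxy-3-methyl-6-(prop-1-en-2-yl)deca-2,8-dienal (alkene isomer mixtures) | CC(=C)[C@@H](CC=C(C)OC)CCC(C)=CC=O
F2 | step 7 | (4aS,7R,8aR)-7-(3-chloroprop-1-en-2-yl)-4a-methyl-3,4,4a,5,6,7,8,8a-octahydronaphthalen-1-yl trifluoromethanesulfonate | C=C(CCl)[C@@H]1CC[C@@]2(C)CCC=C(OS(=O)(=O)C(F)(F)F)[C@@H]2C1
F3 | step 7 | 2-[(2R,4aS,8aR)-4a-methyl-8-(trifluoromethanesulfonyloxy)-1,2,3,4,4a,5,6,8a-octahydronaphthalen-2-yl]prop-2-en-1-yl acetate | C=C(COC(C)=O)[C@@H]1CC[C@@]2(C)CCC=C(OS(=O)(=O)C(F)(F)F)[C@@H]2C1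
F4 | step 10 | methyl 2-[(2R,4aR,8aR)-8-formyl-4a-methyl-1,2,3,4,4a,5,6,8a-octahydronaphthalen-2-yl]prop-2-enoate | C=C(C(=O)OC)[C@@H]1CC[C@@]2(C)CCC=C(C=O)[C@@H]2C1
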